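The runs are calculated on assumed constants; noise was put on by code.

**Two questions.** Two apparent orders are asked of the flask at 30% conversion.

1. apparent order in free enzyme when 30% of the starting material are converted (percent change of the rate of making target for one percent more free enzyme charged)
2. apparent order in second substrate when 30% of the starting material are converted (percent change of the rate of making target for one percent more second substrate charged)

| setting | ochre | grey | red | flask |
|---|---|---|---|---|
| starting material | 0.050 M | 0.050 M | 0.050 M | 0.050 M |
| second substrate | 0.075 M | 0.075 M | 0.037 M | 0.0750 M |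
| free enzyme | 6 µM | 14 µM | 9 µM | 9.0 µM |
| remark | run made earlier | run made earlier | run made earlier |  |

| run | time / min | target / % | starting material / % |
|---|---|---|---|
| ochre | 1.33 | 22 | 77 |
| ochre | 2.50 | 39 | 59 |
| ochre | 4.00 | 60 | 37 |
| ochre | 5.00 | 68 | 30 |
| ochre | 6.00 | 82 | 18 |
| grey | 0.500 | 17 | 83 |
| grey | 0.833 | 32 | 69 |
| grey | 1.50 | 53 | 45 |
| grey | 3.00 | 94 | 9 |
| grey | 6.00 | 100 | 4 |
| red | 0.500 | 11 | 89 |
| red | 1.50 | 29 | 71 |
| red | 3.00 | 48 | 49 |
| red | 4.00 | 57 | 41 |
| red | 6.00 | 69 | 32 |

(readings scatter by 2 percentage points)

- what was read earlier has a scatter of 2 percentage points, one standard deviation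

**Frozen quantity.** Ochre, grey and the flask share their charges of starting material and second substrate and differ in free enzyme. Near that conversion, grey gives 36.4 µM·min of enzyme dose, the free enzyme charged times the time per fraction of the charge made into target. Ochre gives 36.3 µM·min, nearly the same.

**What matters.** The starting material charge is 0.050 M in every run, so it cancels. One scatter on the grey reading moves the enzyme order by 0.0738. One scatter on the ochre reading moves it by 0.107. One scatter on the red reading moves the substrate order by 0.0976, and one on the grey reading moves that order by 0.0885. The ochre, grey and red readings therefore each count.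

**The reckoning.** The two doses give an enzyme order of 0.994. Red, with 49.3% of the flask's second substrate, reads 29% at 1.50 min, a dose of 46.6 µM·min. This reckoning therefore commits to a substrate order of 0.346, a mean over the way to that conversion. The forecast gives 1 and 0.25, lower on the second substrate, holding that the order “falls toward the flask's charge”.

**The flask.**

    starting material + free enzyme ⇌ first complex (K = 310 M⁻¹, k = 11000 M⁻¹ s⁻¹)
    first complex ⇌ loaded enzyme + first product (K = 0.0560 M, k = 3400 min⁻¹)
    second substrate + loaded enzyme ⇌ second complex (K = 95.0 M⁻¹, k = 1.40 × 10⁵ M⁻¹ min⁻¹)
    second complex → free enzyme + target (k = 4600 min⁻¹)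

The flask gives 1.0 in free enzyme and 0.32 in second substrate. At 0.500 min it holds 42.9% of the catalyst charged as first complex, the largest form and resting state, and 19.0% as loaded enzyme. The grey dose, spread over the flask's 9.0 µM, puts 30% conversion at 1.21 min, and the flask reaches it at 1.22 min.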